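**Retrosynthetic overview**
- Target ⇐ its 4‑O‑TIPS ether. The furan ring (ring B) is made last, by Sonogashira coupling and 5‑endo cyclisation of an o‑iodophenol (ring A) with an aryl alkyne (rings C and D).
- Ring A piece ⇐ phloroglucinol. The (R) centre comes from SN2 opening of (2S,3S)-2,3-dimethyloxirane by an aryllithium, then oxidation and methylenation. Because the arene is symmetric the iodination is unambiguous, and MOM versus TIPS decides which oxygen closes the furan.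
- Ring C/D piece ⇐ 3,5-dihydroxybenzaldehyde. Both prenyl groups come from a twofold aromatic Claisen rearrangement, ring D from acid cyclisation of one prenyl/phenol pair, and the alkyne from Ohira–Bestmann homologation.
- Ring order: rings A and C are bought as arenes, ring D (dihydropyran) is closed first, ring B (furan) last.

Assumption: (2S,3S)-2,3-dimethyloxirane is bought as the single enantiomer; the stereocentre of the target is (R).

**Step 1**
Reactants: 1 benzene-1,3,5-triol (phloroglucinol)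
Product: 2 5-(triisopropylsilyloxy)benzene-1,3-diol
Conditions: TIPSCl (1 equiv), imidazole, DMF, 0 °C to rt; 1 in threefold excess
Reagents that add atoms: triisopropylsilyl chloride (TIPSCl), CC(C)[Si](Cl)(C(C)C)C(C)C
Why: Statistical O‑silylation, kept at the mono stage by the excess of cheap water‑soluble triol, marks the oxygen that becomes the 4‑OH and must not close the furan.

**Step 2**
Reactants: 2 5-(triisopropylsilyloxy)benzene-1,3-diol
Product: 3 [3,5-bis(methoxymethoxy)phenoxy]triisopropylsilane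
Conditions: MOMCl, i-Pr2NEt, CH2Cl2, 0 °C to rt
Reagents that add atoms: chloromethyl methyl ether (MOMCl), COCCl
Why: O‑Alkylation of both phenols gives two MOM ethers that later direct lithiation to the carbon between them.

**Step 3**
Reactants: 3 [3,5-bis(methoxymethoxy)phenoxy]triisopropylsilane; 4 (2S,3S)-2,3-dimethyloxirane
Product: 6 (2S,3S)-3-[2,6-bis(methoxymethoxy)-4-(triisopropylsilyloxy)phenyl]butan-2-ol, via aryllithium 5 (not isolated)
Conditions: n-BuLi, THF, 0 °C; then 4, BF3·OEt2, −78 °C; H2O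
Reagents that add atoms: none
Why: Directed ortho‑metalation between the two MOM ethers gives the aryllithium, which opens the BF3‑activated trans‑epoxide by SN2 attack with inversion, so the (2S,3S)-epoxide sets the (3S) benzylic centre that becomes the (R) centre of the target.

**Step 4**
Reactants: 6 (2S,3S)-3-[2,6-bis(methoxymethoxy)-4-(triisopropylsilyloxy)phenyl]butan-2-ol
Product: 7 (3S)-3-[2,6-bis(methoxymethoxy)-4-(triisopropylsilyloxy)phenyl]butan-2-one
Conditions: Dess–Martin periodinane, CH2Cl2, 0 °C to rt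
Reagents that add atoms: none
Why: Dess–Martin oxidation is non‑basic, so the enolisable α‑aryl stereocentre is not epimerised.

**Step 5**
Reactants: 7 (3S)-3-[2,6-bis(methoxymethoxy)-4-(triisopropylsilyloxy)phenyl]butan-2-one
Product: 8 {3,5-bis(methoxymethoxy)-4-[(2R)-3-methylbut-3-en-2-yl]phenoxy}triisopropylsilane
Conditions: Cp2Ti(μ-CH2)(μ-Cl)AlMe2 (Tebbe reagent), THF–toluene, −40 to 0 °C
Reagents that add atoms: Tebbe reagent Cp2Ti(μ-CH2)(μ-Cl)AlMe2, C[Al-]1(C)C[Ti](C2C=CC=C2)(C2C=CC=C2)[Cl+]1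
Why: Tebbe methylenation is a non‑basic carbonyl olefination, so the ketone becomes the isopropenyl group without enolising the neighbouring stereocentre (the descriptor changes from S to R only through the priority rules).

**Step 6**
Reactants: 8 {3,5-bis(methoxymethoxy)-4-[(2R)-3-methylbut-3-en-2-yl]phenoxy}triisopropylsilane
Product: 9 {2-iodo-3,5-bis(methoxymethoxy)-4-[(2R)-3-methylbut-3-en-2-yl]phenoxy}triisopropylsilane
Conditions: NIS (1.0 equiv), MeCN, −20 to 0 °C, dark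
Reagents that add atoms: N-iodosuccinimide (NIS), O=C1CCC(=O)N1I
Why: Electrophilic aromatic iodination gives one regioisomer because the two free ring positions are equivalent, and the tri‑oxygenated arene reacts far faster than the 1,1‑disubstituted alkene.

**Step 7**
Reactants: 9 {2-iodo-3,5-bis(methoxymethoxy)-4-[(2R)-3-methylbut-3-en-2-yl]phenoxy}triisopropylsilane
Product: 10 4-iodo-2-[(2R)-3-methylbut-3-en-2-yl]-5-(triisopropylsilyloxy)benzene-1,3-diol
Conditions: ZnBr2, n-PrSH, CH2Cl2, 0 °C, 10 min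
Reagents that add atoms: none
Why: Lewis acid‑assisted thiolysis of the MOM acetals frees both phenols quickly under aprotic conditions that spare the TIPS ether, the aryl iodide and the acid‑sensitive o‑hydroxyaryl/isopropenyl pair.

**Step 8**
Reactants: 11 3,5-dihydroxybenzaldehyde; 12 3-chloro-3-methylbut-1-yne
Product: 13 3,5-bis[(2-methylbut-3-yn-2-yl)oxy]benzaldehyde
Conditions: 12 (3 equiv), DBU, CuCl2·2H2O (1 mol %), MeCN, 0 °C
Reagents that add atoms: none
Why: Copper‑catalysed propargylic substitution O‑alkylates both phenols with the tertiary propargylic chloride.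

**Step 9**
Reactants: 13 3,5-bis[(2-methylbut-3-yn-2-yl)oxy]benzaldehyde
Product: 14 3,5-bis[(2-methylbut-3-en-2-yl)oxy]benzaldehyde
Conditions: H2 (1 atm), Pd/CaCO3 poisoned with Pb(OAc)2 (Lindlar catalyst), quinoline, EtOAc, rt
Reagents that add atoms: none
Why: Lindlar semihydrogenation stops at the alkene and leaves the aldehyde untouched.

**Step 10**
Reactants: 14 3,5-bis[(2-methylbut-3-en-2-yl)oxy]benzaldehyde
Product: 15 3,5-dihydroxy-2,6-bis(3-methylbut-2-en-1-yl)benzaldehyde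
Conditions: PhNEt2, 130 °C
Reagents that add atoms: none
Why: Twofold aromatic Claisen rearrangement ([3,3] shift, then tautomerisation) should deliver each prenyl group to the ortho carbon next to the formyl group, the site favoured by a meta acceptor and lying para to the other oxygen.

**Step 11**
Reactants: 15 3,5-dihydroxy-2,6-bis(3-methylbut-2-en-1-yl)benzaldehyde
Product: 16 7-hydroxy-2,2-dimethyl-6-(3-methylbut-2-en-1-yl)-3,4-dihydro-2H-chromene-5-carbaldehyde
Conditions: Amberlyst 15 (sulfonic acid resin), CH2Cl2, rt, stopped near half conversion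
Reagents that add atoms: none
Why: Acid‑catalysed Markovnikov hydroalkoxylation of one prenyl alkene by its neighbouring phenol closes ring D; the two pairs are equivalent, so the reaction is statistical, is stopped early, and unreacted 15 is recycled.

**Step 12**
Reactants: 16 7-hydroxy-2,2-dimethyl-6-(3-methylbut-2-en-1-yl)-3,4-dihydro-2H-chromene-5-carbaldehyde
Product: 17 5-ethynyl-2,2-dimethyl-6-(3-methylbut-2-en-1-yl)-3,4-dihydro-2H-chromen-7-ol
Conditions: dimethyl (1-diazo-2-oxopropyl)phosphonate, K2CO3, MeOH, 0 °C to rt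
Reagents that add atoms: dimethyl (1-diazo-2-oxopropyl)phosphonate, CC(=O)C(=[N+]=[N-])P(=O)(OC)OC
Why: Seyferth–Gilbert homologation with the Ohira–Bestmann reagent turns the aldehyde into the terminal alkyne under mild carbonate conditions that tolerate the free phenol and the prenyl group.

**Step 13**
Reactants: 10 4-iodo-2-[(2R)-3-methylbut-3-en-2-yl]-5-(triisopropylsilyloxy)benzene-1,3-diol; 17 5-ethynyl-2,2-dimethyl-6-(3-methylbut-2-en-1-yl)-3,4-dihydro-2H-chromen-7-ol
Product: 19 2-[7-hydroxy-2,2-dimethyl-6-(3-methylbut-2-en-1-yl)-3,4-dihydro-2H-chromen-5-yl]-7-[(2R)-3-methylbut-3-en-2-yl]-4-(triisopropylsilyloxy)-1-benzofuran-6-ol, via alkynylphenol 18 (not isolated)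
Conditions: PdCl2(PPh3)2 (5 mol %), CuI (10 mol %), Et3N, DMF, 70 °C
Reagents that add atoms: none
Why: Sonogashira coupling is followed by 5‑endo‑dig heteroannulation, and only the free hydroxyl ortho to the alkyne can add because the other ortho oxygen carries TIPS, so the side chain ends up at C7.

**Step 14**
Reactants: 19 2-[7-hydroxy-2,2-dimethyl-6-(3-methylbut-2-en-1-yl)-3,4-dihydro-2H-chromen-5-yl]-7-[(2R)-3-methylbut-3-en-2-yl]-4-(triisopropylsilyloxy)-1-benzofuran-6-ol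
Product: 20 2-[7-hydroxy-2,2-dimethyl-6-(3-methylbut-2-en-1-yl)-3,4-dihydro-2H-chromen-5-yl]-7-[(2R)-3-methylbut-3-en-2-yl]-1-benzofuran-4,6-diol
Conditions: TBAF, AcOH, THF, 0 °C
Reagents that add atoms: none
Why: Fluoride‑induced desilylation buffered with acetic acid frees the 4‑OH without touching the alkenes or the stereocentre.

**Compound list**
1 | benzene-1,3,5-triol (phloroglucinol) | Oc1cc(O)cc(O)c1 | starting material
2 | 5-(triisopropylsilyloxy)benzene-1,3-diol | Oc1cc(O)cc(O[Si](C(C)C)(C(C)C)C(C)C)c1 | intermediate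
3 | [3,5-bis(methoxymethoxy)phenoxy]triisopropylsilane | COCOc1cc(OCOC)cc(O[Si](C(C)C)(C(C)C)C(C)C)c1 | intermediate
4 | (2S,3S)-2,3-dimethyloxirane | C[C@@H]1O[C@H]1C | starting material
5 | [2,6-bis(methoxymethoxy)-4-(triisopropylsilyloxy)phenyl]lithium | COCOc1cc(O[Si](C(C)C)(C(C)C)C(C)C)cc(OCOC)c1[Li] | intermediate
6 | (2S,3S)-3-[2,6-bis(methoxymethoxy)-4-(triisopropylsilyloxy)phenyl]butan-2-ol | C[C@H](O)[C@@H](C)c1c(OCOC)cc(O[Si](C(C)C)(C(C)C)C(C)C)cc1OCOC | intermediate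
7 | (3S)-3-[2,6-bis(methoxymethoxy)-4-(triisopropylsilyloxy)phenyl]butan-2-one | CC(=O)[C@@H](C)c1c(OCOC)cc(O[Si](C(C)C)(C(C)C)C(C)C)cc1OCOC | intermediate
8 | {3,5-bis(methoxymethoxy)-4-[(2R)-3-methylbut-3-en-2-yl]phenoxy}triisopropylsilane | C=C(C)[C@@H](C)c1c(OCOC)cc(O[Si](C(C)C)(C(C)C)C(C)C)cc1OCOC | intermediate
9 | {2-iodo-3,5-bis(methoxymethoxy)-4-[(2R)-3-methylbut-3-en-2-yl]phenoxy}triisopropylsilane | C=C(C)[C@@H](C)c1c(OCOC)cc(O[Si](C(C)C)(C(C)C)C(C)C)c(I)c1OCOC | intermediate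
10 | 4-iodo-2-[(2R)-3-methylbut-3-en-2-yl]-5-(triisopropylsilyloxy)benzene-1,3-diol | C=C(C)[C@@H](C)c1c(O)cc(O[Si](C(C)C)(C(C)C)C(C)C)c(I)c1O | intermediate
11 | 3,5-dihydroxybenzaldehyde | O=Cc1cc(O)cc(O)c1 | starting material
12 | 3-chloro-3-methylbut-1-yne | C#CC(C)(C)Cl | starting material
13 | 3,5-bis[(2-methylbut-3-yn-2-yl)oxy]benzaldehyde | O=Cc1cc(OC(C)(C)C#C)cc(OC(C)(C)C#C)c1 | intermediate
14 | 3,5-bis[(2-methylbut-3-en-2-yl)oxy]benzaldehyde | O=Cc1cc(OC(C)(C)C=C)cc(OC(C)(C)C=C)c1 | intermediate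
15 | 3,5-dihydroxy-2,6-bis(3-methylbut-2-en-1-yl)benzaldehyde | O=Cc1c(CC=C(C)C)c(O)cc(O)c1CC=C(C)C | intermediate
16 | 7-hydroxy-2,2-dimethyl-6-(3-methylbut-2-en-1-yl)-3,4-dihydro-2H-chromene-5-carbaldehyde | O=Cc1c(CC=C(C)C)c(O)cc2c1CCC(C)(C)O2 | intermediate
17 | 5-ethynyl-2,2-dimethyl-6-(3-methylbut-2-en-1-yl)-3,4-dihydro-2H-chromen-7-ol | C#Cc1c(CC=C(C)C)c(O)cc2c1CCC(C)(C)O2 | intermediate
18 | 4-{[7-hydroxy-2,2-dimethyl-6-(3-methylbut-2-en-1-yl)-3,4-dihydro-2H-chromen-5-yl]ethynyl}-2-[(2R)-3-methylbut-3-en-2-yl]-5-(triisopropylsilyloxy)benzene-1,3-diol | C=C(C)[C@@H](C)c1c(O)cc(O[Si](C(C)C)(C(C)C)C(C)C)c(C#Cc2c(CC=C(C)C)c(O)cc3c2CCC(C)(C)O3)c1O | intermediate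
19 | 2-[7-hydroxy-2,2-dimethyl-6-(3-methylbut-2-en-1-yl)-3,4-dihydro-2H-chromen-5-yl]-7-[(2R)-3-methylbut-3-en-2-yl]-4-(triisopropylsilyloxy)-1-benzofuran-6-ol | C=C(C)[C@@H](C)c1c(O)cc(O[Si](C(C)C)(C(C)C)C(C)C)c2cc(-c3c(CC=C(C)C)c(O)cc4c3CCC(C)(C)O4)oc12 | intermediate
20 | 2-[7-hydroxy-2,2-dimethyl-6-(3-methylbut-2-en-1-yl)-3,4-dihydro-2H-chromen-5-yl]-7-[(2R)-3-methylbut-3-en-2-yl]-1-benzofuran-4,6-diol | C=C(C)[C@@H](C)c1c(O)cc(O)c2cc(-c3c(CC=C(C)C)c(O)cc4c3CCC(C)(C)O4)oc12 | target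

**Totals**
Total steps: 14. Longest linear sequence: 9 steps (steps 1 to 7, then 13 and 14).

**Steps most likely to fail, each with one fallback**

Step 3. The hindered aryllithium may open the 2,3-disubstituted epoxide poorly. The fallback sets out from 3 and comes back at 7, replacing the epoxide opening by an Evans alkylation. 3 is lithiated to 5 as before and opened onto oxirane (BF3·OEt2, −78 °C) to give 2-[2,6-bis(methoxymethoxy)-4-(triisopropylsilyloxy)phenyl]ethan-1-ol F1. TEMPO/PhI(OAc)2 in MeCN–H2O gives [2,6-bis(methoxymethoxy)-4-(triisopropylsilyloxy)phenyl]acetic acid F2. DCC/DMAP coupling with (4S)-4-benzyl-1,3-oxazolidin-2-one gives (4S)-4-benzyl-3-{[2,6-bis(methoxymethoxy)-4-(triisopropylsilyloxy)phenyl]acetyl}-1,3-oxazolidin-2-one F3. NaHMDS then MeI at −78 °C, with methyl entering anti to the benzyl group, gives (4S)-4-benzyl-3-{(2S)-2-[2,6-bis(methoxymethoxy)-4-(triisopropylsilyloxy)phenyl]propanoyl}-1,3-oxazolidin-2-one F4. MeONHMe·HCl/AlMe3 gives (2S)-2-[2,6-bis(methoxymethoxy)-4-(triisopropylsilyloxy)phenyl]-N-methoxy-N-methylpropanamide F5, and MeMgBr at 0 °C gives 7.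

Step 10. The second [3,3] shift may go to the carbon between the two oxygens. The fallback sets out from 11 and comes back at 15, placing the prenyl groups by halogenation and cross‑coupling. MOMCl/i-Pr2NEt gives 3,5-bis(methoxymethoxy)benzaldehyde F6. NBS (2.1 equiv, MeCN) brominates para to each ether oxygen to give 2,6-dibromo-3,5-bis(methoxymethoxy)benzaldehyde F7. Twofold Stille coupling with tributyl(3-methylbut-2-en-1-yl)stannane (Pd(PPh3)4, DMF, 100 °C) gives 3,5-bis(methoxymethoxy)-2,6-bis(3-methylbut-2-en-1-yl)benzaldehyde F8, and ZnBr2/n-PrSH in CH2Cl2 gives 15.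

Step 13. The electron‑rich, doubly ortho‑substituted iodoresorcinol may couple sluggishly or give alkyne homocoupling. The fallback sets out from 9 and 17 and comes back at 18, separating coupling from ring closure. The fully protected iodide 9 is coupled with 17 (PdCl2(PPh3)2, CuI, i-Pr2NH, THF, 50 °C) to give 5-({2,4-bis(methoxymethoxy)-3-[(2R)-3-methylbut-3-en-2-yl]-6-(triisopropylsilyloxy)phenyl}ethynyl)-2,2-dimethyl-6-(3-methylbut-2-en-1-yl)-3,4-dihydro-2H-chromen-7-ol F9. ZnBr2/n-PrSH then gives 18, now isolated, and Ph3PAuCl/AgOTf (2 mol %) in CH2Cl2 at rt closes the furan to 19.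

**Further compounds**
F1 | step 3 | 2-[2,6-bis(methoxymethoxy)-4-(triisopropylsilyloxy)phenyl]ethan-1-ol | OCCc1c(OCOC)cc(O[Si](C(C)C)(C(C)C)C(C)C)cc1OCOC
F2 | step 3 | [2,6-bis(methoxymethoxy)-4-(triisopropylsilyloxy)phenyl]acetic acid | OC(=O)Cc1c(OCOC)cc(O[Si](C(C)C)(C(C)C)C(C)C)cc1OCOC
F3 | step 3 | (4S)-4-benzyl-3-{[2,6-bis(methoxymethoxy)-4-(triisopropylsilyloxy)phenyl]acetyl}-1,3-oxazolidin-2-one | O=C(Cc1c(OCOC)cc(O[Si](C(C)C)(C(C)C)C(C)C)cc1OCOC)N1[C@@H](Cc2ccccc2)COC1=O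
F4 | step 3 | (4S)-4-benzyl-3-{(2S)-2-[2,6-bis(methoxymethoxy)-4-(triisopropylsilyloxy)phenyl]propanoyl}-1,3-oxazolidin-2-one | O=C([C@@H](C)c1c(OCOC)cc(O[Si](C(C)C)(C(C)C)C(C)C)cc1OCOC)N1[C@@H](Cc2ccccc2)COC1=O
F5 | step 3 | (2S)-2-[2,6-bis(methoxymethoxy)-4-(triisopropylsilyloxy)phenyl]-N-methoxy-N-methylpropanamide | CON(C)C(=O)[C@@H](C)c1c(OCOC)cc(O[Si](C(C)C)(C(C)C)C(C)C)cc1OCOC
F6 | step 10 | 3,5-bis(methoxymethoxy)benzaldehyde | O=Cc1cc(OCOC)cc(OCOC)c1
F7 | step 10 | 2,6-dibromo-3,5-bis(methoxymethoxy)benzaldehyde | O=Cc1c(Br)c(OCOC)cc(OCOC)c1Br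
F8 | step 10 | 3,5-bis(methoxymethoxy)-2,6-bis(3-methylbut-2-en-1-yl)benzaldehyde | O=Cc1c(CC=C(C)C)c(OCOC)cc(OCOC)c1CC=C(C)C
F9 | step 13 | 5-({2,4-bis(methoxymethoxy)-3-[(2R)-3-methylbut-3-en-2-yl]-6-(triisopropylsilyloxy)phenyl}ethynyl)-2,2-dimethyl-6-(3-methylbut-2-en-1-yl)-3,4-dihydro-2H-chromen-7-ol | C=C(C)[C@@H](C)c1c(OCOC)cc(O[Si](C(C)C)(C(C)C)C(C)C)c(C#Cc2c(CC=C(C)C)c(O)cc3c2CCC(C)(C)O3)c1OCOC
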